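1. Hold your hunch that Thursday's, with the coupling partner fed slowly, spares the target until you have seen one number. The flasks, readings and questions were these:

| flask | starting material | coupling partner | remark | time |
|---|---|---|---|---|
| north-west | 0.40 M | 0.44 M | run made earlier |  |
| east | 0.40 M | 0.22 M | run made earlier |  |
| west | 0.40 M | 0.88 M | run made earlier |  |
| south-west | 0.80 M | 0.44 M | run made earlier |  |
| Tuesday's | 0.40 M | 0.440 M | a closed flask charged with all of it at once and left for 4.0 d | 4.0 d |
| Friday's | 0.40 M (fed, over 3.20 d) | 0.440 M | a stirred flask in which starting material is dosed at a steady rate over 3.20 d without added volume, worked up at 4.0 d | 4.0 d |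
| Thursday's | 0.40 M | 0.440 M (fed, over 3.20 d) | a stirred flask in which coupling partner is dosed at a steady rate over 3.20 d without added volume, worked up at 4.0 d | 4.0 d |
| Monday's | 0.40 M | 0.440 M | a single well-mixed tank run continuously and read at steady state, 4.0 d in it on average |  |

| run | time / d | target / % | side product / % | over-reaction product / % |
|---|---|---|---|---|
| north-west | 0.333 | 22.5 | 15.7 | 3.6 |
| north-west | 1.04 | 29.3 | 32.0 | 14.3 |
| north-west | 1.67 | 28.0 | 38.5 | 21.2 |
| north-west | 3.00 | 21.8 | 43.9 | 30.1 |
| north-west | 4.00 | 18.6 | 45.6 | 34.9 |
| east | 0.208 | 9.4 | 10.6 | 0.2 |
| east | 0.625 | 18.2 | 27.2 | 2.1 |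
| east | 1.04 | 21.3 | 38.9 | 4.0 |
| east | 1.67 | 23.2 | 49.1 | 6.3 |
| east | 2.50 | 22.8 | 56.8 | 9.9 |
| west | 0.500 | 34.6 | 16.8 | 18.8 |
| west | 1.04 | 28.3 | 22.7 | 37.8 |
| west | 1.25 | 25.5 | 23.5 | 44.4 |
| west | 2.08 | 14.6 | 25.6 | 58.1 |
| west | 2.50 | 11.2 | 26.1 | 61.6 |
| south-west | 0.208 | 15.4 | 10.6 | 1.7 |
| south-west | 0.625 | 24.5 | 24.7 | 5.5 |
| south-west | 1.04 | 27.0 | 34.7 | 8.1 |
| south-west | 1.67 | 27.9 | 43.4 | 10.9 |
| south-west | 2.50 | 26.7 | 50.2 | 12.8 |

(each reading ± 0.3 percentage points)

- the stated concentrations are those of everything mixed, before any reaction; amounts are the same in each set-up
- the feed brings no volume worth counting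
- the earlier runs were made in a closed, stirred flask

- the set-up with the highest share of target in all that became target or side product or over-reaction product, at the outlet or at the end ("none" if the first two lie within 2 percentage points) (Tuesday's / Friday's / Thursday's / Monday's / none)
- share of target in all that became target or side product or over-reaction product, at the outlet or at the end, Tuesday's
- share of target in all that became target or side product or over-reaction product, at the outlet or at the end, Friday's
- share of target in all that became target or side product or over-reaction product, at the outlet or at the end, Thursday's
- share of target in all that became target or side product or over-reaction product, at the outlet or at the end, Monday's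

2. I took the first north-west reading. Target plus over-reaction product, over side product, gave 1.66, the selectivity factor between the two routes of starting material. Counting one partner per target and two per over-reaction product, and taking the mean of the start and that reading, I put the partner's average at 0.865 of its charge up to then. Dividing gave 0.520 of the charge, the crossover level: the partner level at which starting material splits equally between the routes. The first west reading gave 0.526 on the same scale.

3. In Thursday's, the feed needed 1.67 d to deliver that much partner, counting none as used. Replacing the rising line by its mean, half the crossover level, I gave side product 66.7% of what turned over.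

4. The last north-west reading kept 34.8% of the coupled material as target. So I reckoned Thursday's at 11.6%. Friday's starts at the whole partner charge, above the crossover level, so I ranked it above Thursday's without a figure of my own.

5. The forecast gave 18.8% for Tuesday's, 22.4% for Friday's, 9.7% for Thursday's and 16.5% for Monday's. It chose Friday's, “favouring target over side product”. Its Thursday's figure was lower than mine.

6. The flasks gave 18.5%, 22.9%, 9.53% and 16.9% in that order, and the best was Friday's.

    starting material + coupling partner → target (k = 0.00180 M⁻¹ min⁻¹)
    starting material → side product (k = 4.20 × 10⁻⁴ min⁻¹)
    coupling partner + target → over-reaction product (k = 0.00150 M⁻¹ min⁻¹)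

In Thursday's, the 1.67 d the feed needed to deliver the crossover level was longer than the 1.1 d half-life of starting material on the side route at 0.745 d. Of the turnover up to 4.0 d, half on the side route was done by 0.744 d, and half on the target route by 1.42 d. With 1.8 M of partner fed instead, the feed delivered the same amount after 0.407 d, and side product ended at 47.7%.

The earlier runs and the new flask are simulated with made-up constants; the scatter is artificial.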